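**Retrosynthetic overview**
- The target comes from a MOM-protected hydroazulene by two late ortho-lithiation/formylations and acid deprotection, after Wolff–Kishner removal of a C-2 ketone that served only as an activating group.
- Key bond C-1–C-1′: intermolecular Michael addition of the γ-carbon of a bicyclic β-keto ester dianion to an o-quinone methide made in situ from a Boc-protected salicylaldehyde and i-BuMgBr; this sets the quaternary and the benzylic centre together.
- Five-membered ring (formed second): Dieckmann closure between an acetate arm on C-3a (zinc enolate coupling to an α-bromo enone) and a propanoate arm on C-8a (zinc enolate coupling to a kinetic vinyl triflate, which also fixes the C-8a=C-8 alkene).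
- C-3a and C-4: hydroxyl-directed hydrogenation of a tetrasubstituted cycloheptenone, relayed from C-7.
- Seven-membered ring (formed first): Ito–Saegusa one-carbon ring expansion of (R)-carvone hydrate, which supplies C-7.

Assumption: the core atoms carry the locants C-1 to C-8a as in an octahydroazulene (C-1 quaternary, C-8a=C-8 the ring alkene), the benzylic carbon is C-1′, and these labels are used for the same atoms in all earlier intermediates.

**Route**

Step 1
Reactants: 1 (R)-(−)-carvone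
Product: 2 (5R)-5-(2-hydroxypropan-2-yl)-2-methylcyclohex-2-en-1-one
Conditions: 50% aq. H2SO4, 0 °C, 24 h
Reagents that add atoms: water, O
Why: Acid-catalysed Markovnikov hydration of the isopropenyl group through the tertiary cation leaves the enone and the existing stereocentre (future C-7) untouched.

Step 2
Reactants: 2 (5R)-5-(2-hydroxypropan-2-yl)-2-methylcyclohex-2-en-1-one
Product: 4 trimethyl{[(5R)-2-methyl-5-{2-[(trimethylsilyl)oxy]propan-2-yl}cyclohex-1-en-1-yl]oxy}silane, via dilithium enolate alkoxide 3 (not isolated)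
Conditions: LiBH(s-Bu)3 (2.2 equiv), THF, −78 °C; then Me3SiCl, Et3N, −78 °C → rt
Reagents that add atoms: chlorotrimethylsilane, C[Si](C)(C)Cl
Why: Conjugate hydride reduction of the enone gives the enolate regiospecifically at the methyl-bearing carbon, and O-silylation traps it together with the tertiary alkoxide; no new stereocentre.

Step 3
Reactants: 4 trimethyl{[(5R)-2-methyl-5-{2-[(trimethylsilyl)oxy]propan-2-yl}cyclohex-1-en-1-yl]oxy}silane
Product: 5 trimethyl{[(3R)-6-methyl-3-{2-[(trimethylsilyl)oxy]propan-2-yl}bicyclo[4.1.0]heptan-1-yl]oxy}silane (both cyclopropane diastereomers)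
Conditions: Et2Zn, CH2I2, CH2Cl2, 0 °C → rt
Reagents that add atoms: diiodomethane, ICI
Why: Simmons–Smith (Furukawa) cyclopropanation of the electron-rich silyl enol ether adds the future C-3a; the two new centres are destroyed in the next step, so their configuration does not matter.

Step 4
Reactants: 5 trimethyl{[(3R)-6-methyl-3-{2-[(trimethylsilyl)oxy]propan-2-yl}bicyclo[4.1.0]heptan-1-yl]oxy}silane
Product: 7 (6R)-6-(2-hydroxypropan-2-yl)-3-methylcyclohept-2-en-1-one, via β-chloro ketone 6 (not isolated)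
Conditions: FeCl3, DMF, 0 °C → rt, aq. HCl work-up; then NaOAc, MeOH, reflux
Reagents that add atoms: none
Why: Ito–Saegusa ring expansion, in which one-electron oxidation of the siloxycyclopropane cleaves the ring-fusion bond to the ring-enlarged β-chloro ketone and E1cB loss of HCl gives the conjugated cycloheptenone.

Step 5
Reactants: 7 (6R)-6-(2-hydroxypropan-2-yl)-3-methylcyclohept-2-en-1-one
Product: 9 (6R)-2-bromo-6-(2-hydroxypropan-2-yl)-3-methylcyclohept-2-en-1-one, via dibromo ketone 8 (not isolated)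
Conditions: Br2, CH2Cl2, 0 °C; then Et3N, 0 °C → rt
Reagents that add atoms: bromine, BrBr
Why: Bromine addition to the enone double bond followed by base-induced dehydrobromination (α-bromination of an enone) gives the vinyl bromide handle at the future C-3a.

Step 6
Reactants: 9 (6R)-2-bromo-6-(2-hydroxypropan-2-yl)-3-methylcyclohept-2-en-1-one; 10 tert-butyl bromoacetate
Product: 12 tert-butyl 2-[(5R)-5-(2-hydroxypropan-2-yl)-2-methyl-7-oxocyclohept-1-en-1-yl]acetate, via zinc enolate 11 (not isolated)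
Conditions: 10 (3 equiv), Zn dust, THF, 40 °C; then 9, Pd(P(t-Bu)3)2 (5 mol%), THF, 50 °C
Reagents that add atoms: none
Why: Negishi-type cross-coupling of the Reformatsky reagent with the α-bromo enone on zerovalent palladium attaches the future C-3/C-2 arm to C-3a, the zinc enolate being too mild to add to the ketone.

Step 7
Reactants: 12 tert-butyl 2-[(5R)-5-(2-hydroxypropan-2-yl)-2-methyl-7-oxocyclohept-1-en-1-yl]acetate
Product: 13 tert-butyl 2-[(1R,2R,5R)-5-(2-hydroxypropan-2-yl)-2-methyl-7-oxocycloheptyl]acetate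
Conditions: H2 (50 bar), [Ir(cod)(PCy3)(py)]PF6 (10 mol%), CH2Cl2, rt
Reagents that add atoms: none
Why: Hydroxyl-directed homogeneous hydrogenation, in which the tertiary alcohol binds the cationic iridium and both hydrogens add syn from the face carrying the hydroxypropyl group, so that H-3a and H-4 end up cis to each other and to that group.

Step 8
Reactants: 13 tert-butyl 2-[(1R,2R,5R)-5-(2-hydroxypropan-2-yl)-2-methyl-7-oxocycloheptyl]acetate
Product: 14 tert-butyl 2-[(1R,2R,5R)-2-methyl-7-oxo-5-{2-[(triethylsilyl)oxy]propan-2-yl}cycloheptyl]acetate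
Conditions: Et3SiOTf, 2,6-lutidine, CH2Cl2, −78 °C
Reagents that add atoms: triethylsilyl trifluoromethanesulfonate, CC[Si](CC)(CC)OS(=O)(=O)C(F)(F)F
Why: Silylation of the tertiary alcohol under non-enolising conditions protects it for the strong-base steps without touching the epimerisable C-3a centre.

Step 9
Reactants: 14 tert-butyl 2-[(1R,2R,5R)-2-methyl-7-oxo-5-{2-[(triethylsilyl)oxy]propan-2-yl}cycloheptyl]acetate
Product: 16 tert-butyl 2-[(1R,4R,7R)-7-methyl-4-{2-[(triethylsilyl)oxy]propan-2-yl}-2-{[(trifluoromethyl)sulfonyl]oxy}cyclohept-2-en-1-yl]acetate, via potassium enolate 15 (not isolated)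
Conditions: KN(SiMe3)2 (1.05 equiv), THF, −78 °C; then PhNTf2, −78 → 0 °C
Reagents that add atoms: N-phenylbis(trifluoromethanesulfonimide), O=S(=O)(N(c1ccccc1)S(=O)(=O)C(F)(F)F)C(F)(F)F
Why: Kinetic deprotonation at the less substituted α-carbon (future C-8) and O-triflation place the double bond at C-8a=C-8 and lock the cis C-3a centre, which is never enolised.

Step 10
Reactants: 16 tert-butyl 2-[(1R,4R,7R)-7-methyl-4-{2-[(triethylsilyl)oxy]propan-2-yl}-2-{[(trifluoromethyl)sulfonyl]oxy}cyclohept-2-en-1-yl]acetate; 17 methyl 2-bromopropanoate (racemic)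
Product: 19 methyl 2-[(3R,6R,7R)-7-(2-tert-butoxy-2-oxoethyl)-6-methyl-3-{2-[(triethylsilyl)oxy]propan-2-yl}cyclohept-1-en-1-yl]propanoate (both epimers at the propanoate carbon), via zinc enolate 18 (not isolated)
Conditions: 17 (2 equiv), Zn dust, THF, 40 °C; then 16, Pd(P(t-Bu)3)2 (5 mol%), LiCl, THF, 60 °C
Reagents that add atoms: none
Why: Palladium-catalysed Negishi-type coupling of the zinc ester enolate with the vinyl triflate joins C-1 (with its methyl group) to C-8a; the C-1 centre forms as a mixture, which is harmless because it is enolised in step 14.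

Step 11
Reactants: 19 methyl 2-[(3R,6R,7R)-7-(2-tert-butoxy-2-oxoethyl)-6-methyl-3-{2-[(triethylsilyl)oxy]propan-2-yl}cyclohept-1-en-1-yl]propanoate
Product: 20 tert-butyl (3aS,4R,7R)-1,4-dimethyl-2-oxo-7-{2-[(triethylsilyl)oxy]propan-2-yl}-1,2,3,3a,4,5,6,7-octahydroazulene-3-carboxylate (epimers at C-1 and C-3)
Conditions: KOt-Bu (1.5 equiv), THF, 0 °C → rt, 30 min; AcOH quench at −78 °C
Reagents that add atoms: none
Why: Dieckmann condensation in which the tert-butyl acetate enolate attacks the methyl ester to close the five-membered ring; the enolisable β-keto ester is the thermodynamic sink and the bulky tert-butyl ester does not act as acceptor.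

Step 12
Reactants: 21 2,4,6-trihydroxybenzaldehyde
Product: 22 2-hydroxy-4,6-bis(methoxymethoxy)benzaldehyde
Conditions: MOMCl (2.1 equiv), i-Pr2NEt, CH2Cl2, 0 °C
Reagents that add atoms: chloromethyl methyl ether, COCCl
Why: Williamson-type O-alkylation stops after two hydroxyls because the remaining ortho hydroxyl is hydrogen-bonded to the aldehyde.

Step 13
Reactants: 22 2-hydroxy-4,6-bis(methoxymethoxy)benzaldehyde
Product: 23 tert-butyl 2-formyl-3,5-bis(methoxymethoxy)phenyl carbonate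
Conditions: Boc2O, i-Pr2NEt, DMAP (cat.), THF, rt
Reagents that add atoms: di-tert-butyl dicarbonate, CC(C)(C)OC(=O)OC(=O)OC(C)(C)C
Why: O-acylation of the phenol installs the carbonate that later migrates to the benzylic oxygen and leaves to unmask the o-quinone methide.

Step 14
Reactants: 20 tert-butyl (3aS,4R,7R)-1,4-dimethyl-2-oxo-7-{2-[(triethylsilyl)oxy]propan-2-yl}-1,2,3,3a,4,5,6,7-octahydroazulene-3-carboxylate; 23 tert-butyl 2-formyl-3,5-bis(methoxymethoxy)phenyl carbonate; 24 isobutylmagnesium bromide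
Product: 28 tert-butyl (1R,3aS,4R,7R)-1-{(1S)-1-[2-hydroxy-4,6-bis(methoxymethoxy)phenyl]-3-methylbutyl}-1,4-dimethyl-2-oxo-7-{2-[(triethylsilyl)oxy]propan-2-yl}-1,2,3,3a,4,5,6,7-octahydroazulene-3-carboxylate, via dilithium dianion 25 (not isolated), via magnesium alkoxide 26 (not isolated), via o-quinone methide 27 (not isolated)
Conditions: 20, LiN(i-Pr)2 (2.2 equiv), THF, −78 → 0 °C; separately 23 (1.3 equiv), i-BuMgBr, THF, −78 → −40 °C; combine at −78 °C, warm to rt; aq. NH4Cl
Reagents that add atoms: none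
Why: Intermolecular Michael addition of the γ-carbon (C-1) of the β-keto ester dianion to the o-quinone methide released from 26 by Boc transfer and elimination, in which C-1 is attacked on the face opposite the C-3a–C-4 bond and a compact lithium-bridged, hetero-Diels–Alder-like transition state (isobutyl turned towards the quinone carbonyl, the small C-1 methyl under the ring) sets the benzylic centre.

Step 15
Reactants: 28 tert-butyl (1R,3aS,4R,7R)-1-{(1S)-1-[2-hydroxy-4,6-bis(methoxymethoxy)phenyl]-3-methylbutyl}-1,4-dimethyl-2-oxo-7-{2-[(triethylsilyl)oxy]propan-2-yl}-1,2,3,3a,4,5,6,7-octahydroazulene-3-carboxylate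
Product: 29 (1R,3aR,4R,7R)-1-{(1S)-1-[2-hydroxy-4,6-bis(methoxymethoxy)phenyl]-3-methylbutyl}-1,4-dimethyl-7-{2-[(triethylsilyl)oxy]propan-2-yl}-3,3a,4,5,6,7-hexahydroazulen-2(1H)-one
Conditions: DMSO/H2O (10:1), 140 °C
Reagents that add atoms: none
Why: Thermal loss of tert-butanol from the tert-butyl β-keto ester (acyl ketene), hydration and decarboxylation of the β-keto acid give the ketone under neutral conditions; C-1 is quaternary, so nothing can epimerise or conjugate.

Step 16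
Reactants: 29 (1R,3aR,4R,7R)-1-{(1S)-1-[2-hydroxy-4,6-bis(methoxymethoxy)phenyl]-3-methylbutyl}-1,4-dimethyl-7-{2-[(triethylsilyl)oxy]propan-2-yl}-3,3a,4,5,6,7-hexahydroazulen-2(1H)-one
Product: 30 (1R,3aR,4R,7R)-1,4-dimethyl-1-{(1S)-3-methyl-1-[2,4,6-tris(methoxymethoxy)phenyl]butyl}-7-{2-[(triethylsilyl)oxy]propan-2-yl}-3,3a,4,5,6,7-hexahydroazulen-2(1H)-one
Conditions: NaH (1.2 equiv), DMF, 0 °C; then MOMCl
Reagents that add atoms: chloromethyl methyl ether, COCCl
Why: Williamson O-alkylation of the phenoxide removes the free ortho phenol, so that neither hemiketal formation nor phenoxide-driven retro-Michael cleavage can interfere later.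

Step 17
Reactants: 30 (1R,3aR,4R,7R)-1,4-dimethyl-1-{(1S)-3-methyl-1-[2,4,6-tris(methoxymethoxy)phenyl]butyl}-7-{2-[(triethylsilyl)oxy]propan-2-yl}-3,3a,4,5,6,7-hexahydroazulen-2(1H)-one
Product: 31 (1R,3aR,4R,7R)-7-(2-hydroxypropan-2-yl)-1,4-dimethyl-1-{(1S)-3-methyl-1-[2,4,6-tris(methoxymethoxy)phenyl]butyl}-3,3a,4,5,6,7-hexahydroazulen-2(1H)-one
Conditions: Bu4NF, THF, 40 °C
Reagents that add atoms: none
Why: Fluoride-induced desilylation frees the tertiary alcohol cleanly before the hot alkaline reduction, which would otherwise cleave the silyl ether in an undefined way.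

Step 18
Reactants: 31 (1R,3aR,4R,7R)-7-(2-hydroxypropan-2-yl)-1,4-dimethyl-1-{(1S)-3-methyl-1-[2,4,6-tris(methoxymethoxy)phenyl]butyl}-3,3a,4,5,6,7-hexahydroazulen-2(1H)-one
Product: 33 2-[(1R,3aR,4R,7R)-1,4-dimethyl-1-{(1R)-3-methyl-1-[2,4,6-tris(methoxymethoxy)phenyl]butyl}-1,2,3,3a,4,5,6,7-octahydroazulen-7-yl]propan-2-ol, via hydrazone 32 (not isolated)
Conditions: N2H4·H2O, KOH, diethylene glycol, 130 → 200 °C
Reagents that add atoms: none
Why: Wolff–Kishner reduction (Huang-Minlon) removes the C-2 carbonyl that served as the activating group; the MOM acetals and the isolated alkene are base-stable and no centre is epimerisable.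

Step 19
Reactants: 33 2-[(1R,3aR,4R,7R)-1,4-dimethyl-1-{(1R)-3-methyl-1-[2,4,6-tris(methoxymethoxy)phenyl]butyl}-1,2,3,3a,4,5,6,7-octahydroazulen-7-yl]propan-2-ol
Product: 35 3-{(1R)-1-[(1R,3aR,4R,7R)-7-(2-hydroxypropan-2-yl)-1,4-dimethyl-1,2,3,3a,4,5,6,7-octahydroazulen-1-yl]-3-methylbutyl}-2,4,6-tris(methoxymethoxy)benzaldehyde, via aryllithium 34 (not isolated)
Conditions: n-BuLi (2.5 equiv), TMEDA, THF, 0 °C; then DMF, −78 °C → rt; aq. NH4Cl
Reagents that add atoms: N,N-dimethylformamide, CN(C)C=O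
Why: Directed ortho-metalation at a ring position flanked by two MOM ethers followed by formylation with DMF; the lithium alkoxide of the tertiary alcohol is inert.

Step 20
Reactants: 35 3-{(1R)-1-[(1R,3aR,4R,7R)-7-(2-hydroxypropan-2-yl)-1,4-dimethyl-1,2,3,3a,4,5,6,7-octahydroazulen-1-yl]-3-methylbutyl}-2,4,6-tris(methoxymethoxy)benzaldehyde
Product: 38 5-{(1R)-1-[(1R,3aR,4R,7R)-7-(2-hydroxypropan-2-yl)-1,4-dimethyl-1,2,3,3a,4,5,6,7-octahydroazulen-1-yl]-3-methylbutyl}-2,4,6-tris(methoxymethoxy)benzene-1,3-dicarbaldehyde, via lithium amino alkoxide 36 (not isolated), via lithiated amino alkoxide 37 (not isolated)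
Conditions: LiN(Me)CH2CH2NMe2 (2.2 equiv, from the amine and n-BuLi), THF, −20 °C; then n-BuLi (3 equiv), −20 → 0 °C; then DMF; aq. NH4Cl
Reagents that add atoms: N,N-dimethylformamide, CN(C)C=O
Why: The aldehyde is masked in situ as its lithium α-amino alkoxide (Comins protection), the last ring position between two MOM ethers undergoes directed ortho-metalation and formylation, and aqueous work-up releases both aldehydes.

Step 21
Reactants: 38 5-{(1R)-1-[(1R,3aR,4R,7R)-7-(2-hydroxypropan-2-yl)-1,4-dimethyl-1,2,3,3a,4,5,6,7-octahydroazulen-1-yl]-3-methylbutyl}-2,4,6-tris(methoxymethoxy)benzene-1,3-dicarbaldehyde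
Product: 39 5-{(1R)-1-[(1R,3aR,4R,7R)-7-(2-hydroxypropan-2-yl)-1,4-dimethyl-1,2,3,3a,4,5,6,7-octahydroazulen-1-yl]-3-methylbutyl}-2,4,6-trihydroxybenzene-1,3-dicarbaldehyde (CNP0281883.1)
Conditions: HCl (1 M in MeOH), THF, 0 °C → rt; aq. NaHCO3 work-up
Reagents that add atoms: none
Why: Acid-catalysed acetal exchange removes the three MOM ethers, each activated by an ortho formyl group, under conditions mild enough for the tertiary alcohol and the trisubstituted alkene.

**Compound list**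

1 | (R)-(−)-carvone | CC1=CC[C@H](CC1=O)C(C)=C | starting material
2 | (5R)-5-(2-hydroxypropan-2-yl)-2-methylcyclohex-2-en-1-one | CC1=CC[C@H](CC1=O)C(C)(C)O | intermediate
3 | dilithium salt of (5R)-5-(2-hydroxypropan-2-yl)-2-methylcyclohex-1-en-1-ol (enolate and alkoxide, not isolated) | CC1=C(O[Li])C[C@@H](CC1)C(C)(C)O[Li] | intermediate
4 | trimethyl{[(5R)-2-methyl-5-{2-[(trimethylsilyl)oxy]propan-2-yl}cyclohex-1-en-1-yl]oxy}silane | CC1=C(O[Si](C)(C)C)C[C@@H](CC1)C(C)(C)O[Si](C)(C)C | intermediate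
5 | trimethyl{[(3R)-6-methyl-3-{2-[(trimethylsilyl)oxy]propan-2-yl}bicyclo[4.1.0]heptan-1-yl]oxy}silane (both cyclopropane diastereomers) | CC12CC2(O[Si](C)(C)C)C[C@@H](CC1)C(C)(C)O[Si](C)(C)C | intermediate
6 | (6R)-3-chloro-6-(2-hydroxypropan-2-yl)-3-methylcycloheptan-1-one (not isolated) | CC1(Cl)CC(=O)C[C@@H](CC1)C(C)(C)O | intermediate
7 | (6R)-6-(2-hydroxypropan-2-yl)-3-methylcyclohept-2-en-1-one | CC1=CC(=O)C[C@@H](CC1)C(C)(C)O | intermediate
8 | (6R)-2,3-dibromo-6-(2-hydroxypropan-2-yl)-3-methylcycloheptan-1-one (not isolated) | CC1(Br)C(Br)C(=O)C[C@@H](CC1)C(C)(C)O | intermediate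
9 | (6R)-2-bromo-6-(2-hydroxypropan-2-yl)-3-methylcyclohept-2-en-1-one | CC1=C(Br)C(=O)C[C@@H](CC1)C(C)(C)O | intermediate
10 | tert-butyl bromoacetate | CC(C)(C)OC(=O)CBr | starting material
11 | bromo(2-tert-butoxy-2-oxoethyl)zinc (Reformatsky reagent, not isolated) | CC(C)(C)OC(=O)C[Zn]Br | intermediate
12 | tert-butyl 2-[(5R)-5-(2-hydroxypropan-2-yl)-2-methyl-7-oxocyclohept-1-en-1-yl]acetate | CC1=C(CC(=O)OC(C)(C)C)C(=O)C[C@@H](CC1)C(C)(C)O | intermediate
13 | tert-butyl 2-[(1R,2R,5R)-5-(2-hydroxypropan-2-yl)-2-methyl-7-oxocycloheptyl]acetate | CC(C)(C)OC(=O)C[C@H]1C(=O)C[C@H](C(C)(C)O)CC[C@H]1C | intermediate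
14 | tert-butyl 2-[(1R,2R,5R)-2-methyl-7-oxo-5-{2-[(triethylsilyl)oxy]propan-2-yl}cycloheptyl]acetate | CC(C)(C)OC(=O)C[C@H]1C(=O)C[C@H](C(C)(C)O[Si](CC)(CC)CC)CC[C@H]1C | intermediate
15 | potassium enolate of 14 towards the ring CH2 (not isolated) | CC(C)(C)OC(=O)C[C@H]1C(O[K])=C[C@H](C(C)(C)O[Si](CC)(CC)CC)CC[C@H]1C | intermediate
16 | tert-butyl 2-[(1R,4R,7R)-7-methyl-4-{2-[(triethylsilyl)oxy]propan-2-yl}-2-{[(trifluoromethyl)sulfonyl]oxy}cyclohept-2-en-1-yl]acetate | CC(C)(C)OC(=O)C[C@H]1C(OS(=O)(=O)C(F)(F)F)=C[C@H](C(C)(C)O[Si](CC)(CC)CC)CC[C@H]1C | intermediate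
17 | methyl 2-bromopropanoate (racemic) | COC(=O)C(C)Br | starting material
18 | bromo(1-methoxy-1-oxopropan-2-yl)zinc (Reformatsky reagent, not isolated) | COC(=O)C(C)[Zn]Br | intermediate
19 | methyl 2-[(3R,6R,7R)-7-(2-tert-butoxy-2-oxoethyl)-6-methyl-3-{2-[(triethylsilyl)oxy]propan-2-yl}cyclohept-1-en-1-yl]propanoate (both epimers at the propanoate carbon) | CC(C)(C)OC(=O)C[C@H]1C(C(C)C(=O)OC)=C[C@H](C(C)(C)O[Si](CC)(CC)CC)CC[C@H]1C | intermediate
20 | tert-butyl (3aS,4R,7R)-1,4-dimethyl-2-oxo-7-{2-[(triethylsilyl)oxy]propan-2-yl}-1,2,3,3a,4,5,6,7-octahydroazulene-3-carboxylate (epimers at C-1 and C-3) | CC1C(=O)C(C(=O)OC(C)(C)C)[C@H]2C1=C[C@H](C(C)(C)O[Si](CC)(CC)CC)CC[C@H]2C | intermediate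
21 | 2,4,6-trihydroxybenzaldehyde | O=Cc1c(O)cc(O)cc1O | starting material
22 | 2-hydroxy-4,6-bis(methoxymethoxy)benzaldehyde | O=Cc1c(O)cc(OCOC)cc1OCOC | intermediate
23 | tert-butyl 2-formyl-3,5-bis(methoxymethoxy)phenyl carbonate | O=Cc1c(OC(=O)OC(C)(C)C)cc(OCOC)cc1OCOC | intermediate
24 | isobutylmagnesium bromide | CC(C)C[Mg]Br | starting material
25 | dilithium dianion of 20 (C-3 ester enolate plus C-1 carbanion, drawn as the bis-enolate, not isolated) | [Li+].[Li+].CC1=C([O-])C(=C([O-])OC(C)(C)C)[C@H]2C1=C[C@H](C(C)(C)O[Si](CC)(CC)CC)CC[C@H]2C | intermediate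
26 | bromomagnesium 1-[2-(tert-butoxycarbonyloxy)-4,6-bis(methoxymethoxy)phenyl]-3-methylbutan-1-olate (racemic, not isolated) | CC(C)CC(O[Mg]Br)c1c(OC(=O)OC(C)(C)C)cc(OCOC)cc1OCOC | intermediate
27 | 3,5-bis(methoxymethoxy)-6-(3-methylbutylidene)cyclohexa-2,4-dien-1-one (o-quinone methide, not isolated) | CC(C)CC=C1C(=O)C=C(OCOC)C=C1OCOC | intermediate
28 | tert-butyl (1R,3aS,4R,7R)-1-{(1S)-1-[2-hydroxy-4,6-bis(methoxymethoxy)phenyl]-3-methylbutyl}-1,4-dimethyl-2-oxo-7-{2-[(triethylsilyl)oxy]propan-2-yl}-1,2,3,3a,4,5,6,7-octahydroazulene-3-carboxylate (epimers at C-3) | CC(C)C[C@@H](c1c(O)cc(OCOC)cc1OCOC)[C@@]1(C)C(=O)C(C(=O)OC(C)(C)C)[C@H]2C1=C[C@H](C(C)(C)O[Si](CC)(CC)CC)CC[C@H]2C | intermediate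
29 | (1R,3aR,4R,7R)-1-{(1S)-1-[2-hydroxy-4,6-bis(methoxymethoxy)phenyl]-3-methylbutyl}-1,4-dimethyl-7-{2-[(triethylsilyl)oxy]propan-2-yl}-3,3a,4,5,6,7-hexahydroazulen-2(1H)-one | CC(C)C[C@@H](c1c(O)cc(OCOC)cc1OCOC)[C@@]1(C)C(=O)C[C@H]2C1=C[C@H](C(C)(C)O[Si](CC)(CC)CC)CC[C@H]2C | intermediate
30 | (1R,3aR,4R,7R)-1,4-dimethyl-1-{(1S)-3-methyl-1-[2,4,6-tris(methoxymethoxy)phenyl]butyl}-7-{2-[(triethylsilyl)oxy]propan-2-yl}-3,3a,4,5,6,7-hexahydroazulen-2(1H)-one | CC(C)C[C@@H](c1c(OCOC)cc(OCOC)cc1OCOC)[C@@]1(C)C(=O)C[C@H]2C1=C[C@H](C(C)(C)O[Si](CC)(CC)CC)CC[C@H]2C | intermediate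
31 | (1R,3aR,4R,7R)-7-(2-hydroxypropan-2-yl)-1,4-dimethyl-1-{(1S)-3-methyl-1-[2,4,6-tris(methoxymethoxy)phenyl]butyl}-3,3a,4,5,6,7-hexahydroazulen-2(1H)-one | CC(C)C[C@@H](c1c(OCOC)cc(OCOC)cc1OCOC)[C@@]1(C)C(=O)C[C@H]2C1=C[C@H](C(C)(C)O)CC[C@H]2C | intermediate
32 | hydrazone of 31 at C-2 (not isolated) | CC(C)C[C@@H](c1c(OCOC)cc(OCOC)cc1OCOC)[C@@]1(C)C(=NN)C[C@H]2C1=C[C@H](C(C)(C)O)CC[C@H]2C | intermediate
33 | 2-[(1R,3aR,4R,7R)-1,4-dimethyl-1-{(1R)-3-methyl-1-[2,4,6-tris(methoxymethoxy)phenyl]butyl}-1,2,3,3a,4,5,6,7-octahydroazulen-7-yl]propan-2-ol | CC(C)C[C@@H](c1c(OCOC)cc(OCOC)cc1OCOC)[C@@]1(C)CC[C@H]2C1=C[C@H](C(C)(C)O)CC[C@H]2C | intermediate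
34 | 3-lithio derivative of 33 as its lithium alkoxide (not isolated) | CC(C)C[C@@H](c1c(OCOC)c([Li])c(OCOC)cc1OCOC)[C@@]1(C)CC[C@H]2C1=C[C@H](C(C)(C)O[Li])CC[C@H]2C | intermediate
35 | 3-{(1R)-1-[(1R,3aR,4R,7R)-7-(2-hydroxypropan-2-yl)-1,4-dimethyl-1,2,3,3a,4,5,6,7-octahydroazulen-1-yl]-3-methylbutyl}-2,4,6-tris(methoxymethoxy)benzaldehyde | CC(C)C[C@@H](c1c(OCOC)c(C=O)c(OCOC)cc1OCOC)[C@@]1(C)CC[C@H]2C1=C[C@H](C(C)(C)O)CC[C@H]2C | intermediate
36 | lithium α-amino alkoxide of 35 with LiN(Me)CH2CH2NMe2, as its lithium alkoxide (not isolated) | CC(C)C[C@@H](c1c(OCOC)c(C(O[Li])N(C)CCN(C)C)c(OCOC)cc1OCOC)[C@@]1(C)CC[C@H]2C1=C[C@H](C(C)(C)O[Li])CC[C@H]2C | intermediate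
37 | ring-lithiated derivative of 36 at the last free aryl position (not isolated) | CC(C)C[C@@H](c1c(OCOC)c(C(O[Li])N(C)CCN(C)C)c(OCOC)c([Li])c1OCOC)[C@@]1(C)CC[C@H]2C1=C[C@H](C(C)(C)O[Li])CC[C@H]2C | intermediate
38 | 5-{(1R)-1-[(1R,3aR,4R,7R)-7-(2-hydroxypropan-2-yl)-1,4-dimethyl-1,2,3,3a,4,5,6,7-octahydroazulen-1-yl]-3-methylbutyl}-2,4,6-tris(methoxymethoxy)benzene-1,3-dicarbaldehyde | CC(C)C[C@@H](c1c(OCOC)c(C=O)c(OCOC)c(C=O)c1OCOC)[C@@]1(C)CC[C@H]2C1=C[C@H](C(C)(C)O)CC[C@H]2C | intermediate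
39 | 5-{(1R)-1-[(1R,3aR,4R,7R)-7-(2-hydroxypropan-2-yl)-1,4-dimethyl-1,2,3,3a,4,5,6,7-octahydroazulen-1-yl]-3-methylbutyl}-2,4,6-trihydroxybenzene-1,3-dicarbaldehyde | CC(C)C[C@@H](c1c(O)c(C=O)c(O)c(C=O)c1O)[C@@]1(C)CC[C@H]2C1=C[C@H](C(C)(C)O)CC[C@H]2C | target

**Totals**
Total step count: 21. Longest linear sequence: 19 steps (steps 1–11 and 14–21); steps 12–13 make the aromatic fragment.

**The three steps most likely to fail**

Step 14 (key Michael addition). A tertiary carbanion must form a quaternary centre next to a doubly ortho-substituted benzylic carbon. Attack through C-8 instead of C-1 is possible, and the benzylic configuration rests on a transition-state model that is not proven for this substrate. Fallback: make the two bonds at the benzylic carbon in the opposite order, setting out from 20. Its dianion 25 is added at −78 °C to the aldehyde of 23 in an aldol addition at C-1, giving the lithium aldolate F1. On warming, the Boc group moves to the new alkoxide and is expelled, which gives the terpene-substituted o-quinone methide F2. Excess i-BuMgBr (24) then adds 1,4 to its exocyclic carbon and the sequence comes back to the route at 28. The benzylic centre is now set by the approach of the Grignard reagent past the quaternary C-1, and the epimers can be separated at 28 if needed.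

Step 7 (directed hydrogenation). The alkene is tetrasubstituted and electron-poor, and the remote tertiary hydroxyl has to outcompete the ketone and ester oxygens as the directing group. Fallback, setting out from 12: Luche reduction (NaBH4, CeCl3·7H2O, MeOH) gives the allylic alcohols. The (5R,7R) epimer, allylic alcohol F3, whose new hydroxyl lies on the face of the hydroxypropyl group, is separated, and the other epimer is returned to 12 with MnO2. The proximal allylic hydroxyl now directs the same iridium catalyst to the same face of an electron-rich alkene, giving the saturated diol F4. Dess–Martin oxidation of the secondary alcohol comes back to the route at 13.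

Step 18 (Wolff–Kishner reduction). Hydrazone formation at a ketone flanked by the quaternary C-1 may be slow, and three aryl MOM ethers must survive KOH at 200 °C. Fallback, setting out from 30 (before desilylation): NaBH4 reduces the C-2 ketone to the secondary alcohol F5. NaH, CS2 and MeI give the xanthate F6. Bu3SnH with AIBN in refluxing toluene (Barton–McCombie) gives the C-2 methylene silyl ether F7. Bu4NF then removes the silyl group and the sequence comes back to the route at 33.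

Further compounds
F1 | step 14 | lithium aldolate from 25 and 23: tert-butyl 1-{[2-(tert-butoxycarbonyloxy)-4,6-bis(methoxymethoxy)phenyl](lithiooxy)methyl}-1,4-dimethyl-2-oxo-7-{2-[(triethylsilyl)oxy]propan-2-yl}-1,2,3,3a,4,5,6,7-octahydroazulene-3-carboxylate, ring configuration as in 28, carbinol carbon undefined | CC(C)(C)OC(=O)Oc1cc(OCOC)cc(OCOC)c1C(O[Li])[C@@]1(C)C(=O)C(C(=O)OC(C)(C)C)[C@H]2C1=C[C@H](C(C)(C)O[Si](CC)(CC)CC)CC[C@H]2C
F2 | step 14 | terpene-substituted o-quinone methide: tert-butyl (1R,3aS,4R,7R)-1-{[2,4-bis(methoxymethoxy)-6-oxocyclohexa-2,4-dien-1-ylidene]methyl}-1,4-dimethyl-2-oxo-7-{2-[(triethylsilyl)oxy]propan-2-yl}-1,2,3,3a,4,5,6,7-octahydroazulene-3-carboxylate | O=C1C=C(OCOC)C=C(OCOC)C1=C[C@@]1(C)C(=O)C(C(=O)OC(C)(C)C)[C@H]2C1=C[C@H](C(C)(C)O[Si](CC)(CC)CC)CC[C@H]2C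
F3 | step 7 | tert-butyl 2-[(5R,7R)-7-hydroxy-5-(2-hydroxypropan-2-yl)-2-methylcyclohept-1-en-1-yl]acetate | CC1=C(CC(=O)OC(C)(C)C)[C@H](O)C[C@@H](CC1)C(C)(C)O
F4 | step 7 | tert-butyl 2-[(1R,2R,5R,7R)-7-hydroxy-5-(2-hydroxypropan-2-yl)-2-methylcycloheptyl]acetate | CC(C)(C)OC(=O)C[C@H]1[C@H](O)C[C@H](C(C)(C)O)CC[C@H]1C
F5 | step 18 | C-2 alcohol from 30 (carbinol configuration undefined, other centres as in 30) | CC(C)C[C@@H](c1c(OCOC)cc(OCOC)cc1OCOC)[C@@]1(C)C(O)C[C@H]2C1=C[C@H](C(C)(C)O[Si](CC)(CC)CC)CC[C@H]2C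
F6 | step 18 | O-alkyl S-methyl xanthate of F5 | CC(C)C[C@@H](c1c(OCOC)cc(OCOC)cc1OCOC)[C@@]1(C)C(OC(=S)SC)C[C@H]2C1=C[C@H](C(C)(C)O[Si](CC)(CC)CC)CC[C@H]2C
F7 | step 18 | triethylsilyl ether of 33 | CC(C)C[C@@H](c1c(OCOC)cc(OCOC)cc1OCOC)[C@@]1(C)CC[C@H]2C1=C[C@H](C(C)(C)O[Si](CC)(CC)CC)CC[C@H]2C
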